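The earlier runs and the new flask come from a simulation from invented constants, noise included.

- Percent of the substrate charged is our unit, an open dimer counting as two, so yields compare directly across charges.

| setting | alder | oak | larch | cedar | epsilon | zeta | gamma | delta |
|---|---|---|---|---|---|---|---|---|
| substrate | 0.051 M | 0.051 M | 0.051 M | 0.10 M | 0.051 M | 0.051 M (fed, over 25 min) | 0.051 M | 0.051 M |
| activator | 0.051 M | 0.025 M | 0.038 M | 0.051 M | 0.0510 M (in portions, 2, over 25 min) | 0.0510 M | 0.0510 M (fed, over 25 min) | 0.0510 M |
| remark | run made earlier | run made earlier | run made earlier | run made earlier | first portion at the start, last at 25 min | all else is in the flask from the start; the feed brings no volume worth counting | all else is in the flask from the start; the feed brings no volume worth counting | everything together at the start |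
| time |  |  |  |  | 30 min | 30 min | 30 min | 30 min |

| run | time / min | open dimer / % | ring / % |
|---|---|---|---|
| alder | 4.00 | 7 | 2 |
| alder | 8.00 | 11 | 6 |
| alder | 12.0 | 13 | 4 |
| alder | 15.0 | 18 | 6 |
| alder | 20.0 | 24 | 6 |
| alder | 25.0 | 28 | 6 |
| alder | 30.0 | 35 | 1 |
| oak | 1.33 | 0 | 0 |
| oak | 2.00 | 2 | 2 |
| oak | 3.00 | 1 | 1 |
| oak | 5.00 | 4 | 1 |
| oak | 8.00 | 9 | 0 |
| oak | 12.0 | 13 | 1 |
| oak | 20.0 | 17 | 2 |
| larch | 1.00 | 2 | 0 |
| larch | 3.00 | 0 | 0 |
| larch | 5.00 | 7 | 3 |
| larch | 8.00 | 10 | 3 |
| larch | 10.0 | 11 | 4 |
| larch | 15.0 | 15 | 0 |
| larch | 20.0 | 19 | 1 |
| cedar | 4.00 | 8 | 2 |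
| cedar | 8.00 | 13 | 2 |
| cedar | 10.0 | 14 | 0 |
| cedar | 15.0 | 22 | 0 |
| cedar | 20.0 | 24 | 0 |

(each reading ± 1.5 percentage points)

- percent here means substrate units held: one open dimer counts as two

1. the flask that comes out highest in amount of open dimer, in percent of the substrate charged, or "all alike" when all lie within 1.5 percentage points (epsilon / zeta / gamma / delta / all alike)
2. open dimer at the end, in percent of the substrate charged, epsilon
3. open dimer at the end, in percent of the substrate charged, zeta
4. open dimer at the end, in percent of the substrate charged, gamma
5. open dimer at the end, in percent of the substrate charged, delta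

- Fastest rung: ring in alder reads 6% at 8.00 min and no later reading lies above it, so we treat ring as a small early pool and follow the dimer.
- Slowest rung: alder's last reading gives a substrate turnover time of 85.7 min, longer than the run, so our reckoning ignores substrate consumption.
- Cedar, with twice alder's substrate, reads 24% against 24% at 20.0 min, so we take the dimer rate as proportional to [substrate].
- Middle rung: oak holds 0.490 of alder's activator yet reaches 0.708 of its dimer at 20.0 min. We assume activator destroys itself in a second-order step and expand the logarithms of that decay to first order in time.
- This gives the activator clock, the first half-life of [activator] by that step at the 0.051 M charge, read as 11.5 min with the full scatter of the readings. It is shorter than the feed. It is also shorter than the 20.0 min of the readings used, so the first-order expansion is stretched and the clock is a rough figure.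
- Dividing the time integral of [substrate][activator] in zeta by that in delta cancels the rate constant. With both species counted in units of their charges, our reckoning gives delta 14.7 min and zeta 6.85 min, a share of 0.465.
- Delta repeats alder's charges, so we expect about 35% there and 16.3% in zeta.
- The forecast, which says “Activator therefore seems not to be used up”, names delta and gives 27% for epsilon, 21% for zeta (above our figure), 26% for gamma and 33.5% for delta.
- The flasks give delta as highest, with epsilon 23.0%, zeta 13.3%, gamma 23.7% and delta 30.1%.

    substrate + activator → activated form (k = 0.00570 L mol⁻¹ s⁻¹)
    activated form ⇌ ring (K = 16.0, k = 0.0430 s⁻¹)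
    substrate + activated form → open dimer (k = 0.820 L mol⁻¹ s⁻¹)
    2 activator → self-condensation product (k = 0.0150 L mol⁻¹ s⁻¹)

- In zeta at 5.76 min, self-condensation uses activator 15 times as fast as substrate captures it. By 30.0 min that ratio has fallen to 1.4, with 22% of the activator left.
- For the neighbour of zeta charged with 0.020 M activator, we reckon a clock of 29.2 min and an integral of 10.7 min. Scaling zeta's 13.3% by charge and integral gives 8.15%, and the computed flask gives 8.44%.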